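**Retrosynthetic overview**

1. Guidongnin C ⇐ 16-methylene-11,15-dione 24 by one dissolving-metal reduction (sets C11 and C16). Ring D ⇐ intramolecular Michael addition of a C8 acetyl group (C16) to the ring C enone carbon C13.
2. Ring C and the δ-lactone together ⇐ ester-tethered intramolecular Diels–Alder reaction that forms C8–C9 and C13–C14. The diene is the C10-bound 2-silyloxydiene C9=C11–C12=C13 and the dienophile is the acrylate C8=C14 on the C20 oxygen.
3. Enabling feature: C8–C9 is the bond shared by ring C and the six-membered lactone C7–O–C20–C10–C9–C8. The lactone ester is therefore a built-in four-atom tether from C8 to C10 (next to C9), and the C11 oxygen is carried as the silyloxy group of the diene.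
4. Ring A with its γ-lactone ⇐ a first ester-tethered intramolecular Diels–Alder reaction (C4–C5 and C1–C10). C10 is made quaternary by alkylation of the C20 aldehyde.
5. Order of ring formation: ring A + γ-lactone → δ-lactone + ring C → ring D.

Key step: step 11

Remark: locants C1–C20 in names and explanations follow the ent-kaurane numbering of the target (C6/C19 γ-lactone, C7/C20 δ-lactone). Compounds 2 and 5 are taken as catalogue compounds. The carbinol carbon of 16 is carried as both epimers and becomes a ketone in step 13.

**Route**

Step 1
Reactants: 1 acrolein; 2 ethyl 2-[bis(2,2,2-trifluoroethoxy)phosphoryl]propanoate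
Product: 3 ethyl (2Z)-2-methylpenta-2,4-dienoate
Conditions: KN(SiMe3)2, 18-crown-6, THF, −78 °C
Reagents that add atoms: none
Why: Still–Gennari variant of the Horner–Wadsworth–Emmons olefination, in which the electron-poor phosphonate under dissociating conditions eliminates from the kinetic adduct and should give the (Z)-trisubstituted dienoate, with the ester carbon cis to the vinyl group.

Step 2
Reactants: 3 ethyl (2Z)-2-methylpenta-2,4-dienoate
Product: 4 (2Z)-2-methylpenta-2,4-dien-1-ol
Conditions: iBu2AlH, CH2Cl2, −78 °C
Reagents that add atoms: none
Why: Hydride 1,2-reduction of the conjugated ester to the allylic alcohol should leave the (Z)-diene geometry untouched.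

Step 3
Reactants: 4 (2Z)-2-methylpenta-2,4-dien-1-ol; 5 (2E)-4-oxobut-2-enoic acid
Product: 6 (2Z)-2-methylpenta-2,4-dien-1-yl (2E)-4-oxobut-2-enoate
Conditions: DCC, DMAP (cat.), CH2Cl2, 0 °C
Reagents that add atoms: none
Why: Steglich esterification joins dienol and aldehyde acid under neutral conditions that should neither isomerise the diene nor touch the enal.

Step 4
Reactants: 6 (2Z)-2-methylpenta-2,4-dien-1-yl (2E)-4-oxobut-2-enoate
Product: 7 ring A cyclohexene lactone aldehyde
Conditions: (2R,5R)-5-benzyl-2-tert-butyl-3-methylimidazolidin-4-one·CF3CO2H (20 mol%), MeCN/H2O 95:5, 20 °C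
Reagents that add atoms: none
Why: Proposed new method: iminium formation between the chiral secondary amine and the enal lowers the dienophile LUMO so that the ester-tethered (Z)-diene, which can reach only the cis-fused transition state, closes by an intramolecular Diels–Alder reaction forming C4–C5 and C1–C10, the benzyl arm of the catalyst shielding one face of C5 so that the diene adds to the other and fixes C5 and, through the enforced cis fusion, the quaternary C4 (C10 is also formed but is re-set in step 6); the closest known reaction type is the imidazolidinone-catalysed enantioselective intramolecular Diels–Alder reaction of trienals with carbon or ether tethers, and the new elements are the ester tether and the trisubstituted (Z)-diene terminus that creates a quaternary centre.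

Step 5
Reactants: 7 ring A cyclohexene lactone aldehyde
Product: 8 saturated ring A lactone aldehyde
Conditions: H2 (1 atm), Pd/C, EtOAc, 20 °C
Reagents that add atoms: none
Why: Heterogeneous hydrogenation should saturate the disubstituted ring alkene much faster than it reduces the hindered aldehyde, and it creates no stereocentre.

Step 6
Reactants: 8 saturated ring A lactone aldehyde
Product: 9 quaternary lactone aldehyde amide
Conditions: KN(SiMe3)2, THF, −78 °C; BrCH2C(O)N(OMe)Me, −78 → 0 °C
Reagents that add atoms: 2-bromo-N-methoxy-N-methylacetamide BrCC(=O)N(C)OC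
Why: Alkylation of the potassium enolate of the α-branched aldehyde (the most acidic C–H present) with a reactive α-bromo amide should occur on the convex face of the cis-fused bicycle, anti to the lactone ring on C5, which places the formyl carbon C20 cis to the lactone carbonyl and sets the quaternary C10.

Step 7
Reactants: 9 quaternary lactone aldehyde amide
Product: 10 primary alcohol amide
Conditions: NaBH4, CeCl3·7H2O, MeOH, −78 °C; AcOH quench
Reagents that add atoms: none
Why: Luche-type borohydride reduction is selective for the aldehyde over lactone and N-methoxy-N-methylamide, and low temperature with an acidic quench should keep the C20 alkoxide from opening the neighbouring lactone.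

Step 8
Reactants: 10 primary alcohol amide
Product: 12 hydroxy vinyl ketone, via trimethylsilyl ether 11 (not isolated)
Conditions: Me3SiCl, Et3N, THF, 0 °C; CH2=CHMgBr, −78 → −20 °C; inverse quench into cold 1 M HCl
Reagents that add atoms: chlorotrimethylsilane C[Si](C)(C)Cl (in 11 only); vinylmagnesium bromide C=C[Mg]Br
Why: Weinreb ketone synthesis, in which transient O-silylation masks the alcohol, the magnesium chelate of the N-methoxy-N-methylamide stops after one addition of the vinyl Grignard reagent, and the acidic inverse quench releases vinyl ketone and alcohol without amine conjugate addition.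

Step 9
Reactants: 12 hydroxy vinyl ketone
Product: 13 acrylate vinyl ketone
Conditions: CH2=CHCOCl, iPr2NEt, CH2Cl2, −40 → 0 °C
Reagents that add atoms: acryloyl chloride C=CC(Cl)=O
Why: Acylation of the neopentyl primary alcohol with an acid chloride and a hindered amine installs the acrylate (later C7, C8 and C14) without amine-catalysed dimerisation of the vinyl ketone.

Step 10
Reactants: 13 acrylate vinyl ketone
Product: 14 silyloxydiene acrylate
Conditions: TBSOTf, Et3N, CH2Cl2, −78 → 0 °C
Reagents that add atoms: tert-butyldimethylsilyl trifluoromethanesulfonate CC(C)(C)[Si](C)(C)OS(=O)(=O)C(F)(F)F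
Why: Soft enolisation of the vinyl ketone can occur only toward C9 and should give the (Z)-configured 2-silyloxydiene, with the bulky C10 group cis to oxygen and trans to the vinyl group.

Step 11
Reactants: 14 silyloxydiene acrylate
Product: 15 tetracyclic Diels–Alder adduct
Conditions: PhMe (0.01 M), BHT (cat.), 185 °C, sealed tube
Reagents that add atoms: none
Why: Thermal, concerted but asynchronous [4+2] cycloaddition in which the acrylate C8=C14 adds across the diene termini C9 and C13, forming C8–C9 and C13–C14. The closest known reaction type is the intramolecular Diels–Alder reaction of ester-tethered hexa-3,5-dienyl acrylates and of tethered 2-silyloxydienes, which give fused δ-lactone–cyclohexene products on heating. Ring C closes as the [4+2] ring, and the δ-lactone closes in the fused mode as the six-membered ring that holds the tether atoms C7, O, C20 and C10 together with the new C8–C9 bond. C9 is set relative to C10 by allylic 1,3-strain: the silyloxy group on C11 is cis to the quaternary C10, so the bulkier C5 branch of ring A should turn away from it and lie anti to the diene, which leaves the tethered acrylate only the diene face that gives the required C9 configuration; C8 is formed with H8 cis to H9 through the tether-endo (cis-fused) transition state, but this centre is replaced in step 12. The step needs regioselectivity against the electronic preference of the 2-silyloxydiene (its nucleophilic terminus C9 would pair with C14); this is secured by the short tether, which makes the bridged regioisomer unreachable, and by heating without Lewis acid in a non-polar solvent so that stepwise ionic addition should not compete.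

Step 12
Reactants: 15 tetracyclic Diels–Alder adduct
Product: 16 C8 1-hydroxyethyl adduct
Conditions: LiN(iPr)2, THF, −78 °C; CH3CHO; AcOH, −78 °C
Reagents that add atoms: acetaldehyde CC=O
Why: Directed aldol reaction in which the base removes the more accessible C8–H of the δ-lactone (C5–H of the γ-lactone is flanked by two quaternary carbons) and acetaldehyde should add to the planar C8 enolate on the convex face, anti to the spiro-linked ring A, setting the quaternary C8 with the new carbon cis to H9.

Step 13
Reactants: 16 C8 1-hydroxyethyl adduct
Product: 17 C8 acetyl lactone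
Conditions: DMP (Dess–Martin periodinane), NaHCO3, CH2Cl2, 0 → 20 °C
Reagents that add atoms: none
Why: Dess–Martin oxidation of the secondary alcohol to the methyl ketone under buffered conditions should spare the silyl enol ether and merges the two carbinol epimers.

Step 14
Reactants: 17 C8 acetyl lactone
Product: 18 ring C enone
Conditions: Pd(OAc)2 (1.1 equiv), MeCN, 20 °C
Reagents that add atoms: none
Why: Saegusa–Ito oxidation, in which Pd(OAc)2 turns the silyl enol ether into an oxo-π-allyl palladium species and β-hydride loss from C13 should give the C12=C13 enone regiospecifically.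

Step 15
Reactants: 18 ring C enone
Product: 20 triethylsilyl enol ether, via potassium enolate 19 (not isolated)
Conditions: KN(SiMe3)2, THF, −78 → −20 °C; Et3SiCl, −78 °C
Reagents that add atoms: chlorotriethylsilane CC[Si](Cl)(CC)CC
Why: Kinetic deprotonation of the methyl ketone and intramolecular Michael addition of C16 to the enone carbon C13 should close the five-membered ring D of the bicyclo[3.2.1]octane (the axial C8 acyl group fixes C13), and O-silylation of the resulting C11 enolate masks that ketone for the next step.

Step 16
Reactants: 20 triethylsilyl enol ether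
Product: 24 16-methylene-11,15-dione, via Mannich base 21 (not isolated), via ammonium iodide 22 (not isolated), via silyl enol ether 23 (not isolated)
Conditions: LiN(iPr)2, THF, −78 °C; CH2=NMe2+ I−; MeI, 20 °C; DBU; 1 M HCl, THF, 0 °C
Reagents that add atoms: N,N-dimethylmethyleneiminium iodide C=[N+](C)C.[I-]; iodomethane CI (in 22 only)
Why: Mannich reaction of the only free ketone enolate (C16) with the iminium salt, exhaustive N-methylation, base-induced elimination to the exo-methylene ketone and acid hydrolysis of the silyl enol ether should give the enone diketone.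

Step 17
Reactants: 24 16-methylene-11,15-dione
Product: 25 guidongnin C
Conditions: Li, NH3(l)/THF, t-BuOH (2 equiv), −78 °C; solid NH4Cl, −78 °C
Reagents that add atoms: none
Why: Dissolving-metal reduction in which two electrons convert the α-methylene ketone into its lithium enolate (inert to further reduction), the isolated C11 ketone is reduced through its ketyl to the thermodynamically preferred equatorial alcohol (oxygen anti to the two-carbon bridge), and kinetic protonation of the C15 enolate on quenching should come from the open exo face and place the C16 methyl group endo.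

**Compound list**

1 | acrolein | C=CC=O | starting material
2 | ethyl 2-[bis(2,2,2-trifluoroethoxy)phosphoryl]propanoate | CCOC(=O)C(C)P(=O)(OCC(F)(F)F)OCC(F)(F)F | starting material
3 | ethyl (2Z)-2-methylpenta-2,4-dienoate | CCOC(=O)/C(C)=C\C=C | intermediate
4 | (2Z)-2-methylpenta-2,4-dien-1-ol | OC/C(C)=C\C=C | intermediate
5 | (2E)-4-oxobut-2-enoic acid | O=C/C=C/C(=O)O | starting material
6 | (2Z)-2-methylpenta-2,4-dien-1-yl (2E)-4-oxobut-2-enoate | O=C/C=C/C(=O)OC/C(C)=C\C=C | intermediate
7 | ring A cyclohexene lactone aldehyde: cis-fused γ-lactone (C6 carbonyl on C5, C19H2–O on C4), C4 methyl cis to H5, C2=C3 double bond, C10 formyl trans to the lactone carbonyl | O=C[C@@H]1CC=C[C@@]2(C)COC(=O)[C@H]21 | intermediate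
8 | saturated ring A lactone aldehyde (7 with C2–C3 single bond) | O=C[C@@H]1CCC[C@@]2(C)COC(=O)[C@H]21 | intermediate
9 | quaternary lactone aldehyde amide: C10 bears CHO (cis to the lactone carbonyl) and CH2C(O)N(OMe)Me | CON(C)C(=O)C[C@@]1(CCC[C@@]2(C)COC(=O)[C@H]21)C=O | intermediate
10 | primary alcohol amide: C10 bears CH2OH and CH2C(O)N(OMe)Me | CON(C)C(=O)C[C@@]1(CCC[C@@]2(C)COC(=O)[C@H]21)CO | intermediate
11 | trimethylsilyl ether of 10 | CON(C)C(=O)C[C@@]1(CCC[C@@]2(C)COC(=O)[C@H]21)CO[Si](C)(C)C | intermediate
12 | hydroxy vinyl ketone: C10 bears CH2OH and CH2C(O)CH=CH2 | C=CC(=O)C[C@@]1(CCC[C@@]2(C)COC(=O)[C@H]21)CO | intermediate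
13 | acrylate vinyl ketone: acrylate ester of 12 | C=CC(=O)C[C@@]1(CCC[C@@]2(C)COC(=O)[C@H]21)COC(=O)C=C | intermediate
14 | silyloxydiene acrylate: (Z)-2-(tert-butyldimethylsilyloxy)buta-1,3-dienyl group on C10 (C10 cis to O), acrylate on C20–O | C=C/C(O[Si](C)(C)C(C)(C)C)=C/[C@@]1(CCC[C@@]2(C)COC(=O)[C@H]21)COC(=O)C=C | intermediate
15 | tetracyclic Diels–Alder adduct: ring A with γ-lactone, cis-fused δ-lactone (C7–O–C20), ring C cyclohexene with C11 silyl enol ether (C11=C12), H8 cis to H9 | O=C1OC[C@]4(CCC[C@@]3(C)COC(=O)[C@H]34)[C@@H]2C(O[Si](C)(C)C(C)(C)C)=CCC[C@H]12 | intermediate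
16 | C8 1-hydroxyethyl adduct of 15 (new carbon cis to H9; carbinol carbon as both epimers) | O=C1OC[C@]4(CCC[C@@]3(C)COC(=O)[C@H]34)[C@@H]2C(O[Si](C)(C)C(C)(C)C)=CCC[C@]12C(C)O | intermediate
17 | C8 acetyl lactone (β-keto δ-lactone, C11 silyl enol ether) | O=C1OC[C@]4(CCC[C@@]3(C)COC(=O)[C@H]34)[C@@H]2C(O[Si](C)(C)C(C)(C)C)=CCC[C@]12C(C)=O | intermediate
18 | ring C enone (C11 ketone, C12=C13) with C8 acetyl | O=C1OC[C@]4(CCC[C@@]3(C)COC(=O)[C@H]34)[C@@H]2C(=O)C=CC[C@]12C(C)=O | intermediate
19 | potassium C11 enolate of the ring D-closed 15-ketone | C1C(=O)[C@]23C[C@H]1C=C([O-])[C@H]2[C@@]1(CCC[C@@]2(C)COC(=O)[C@H]21)COC3=O.[K+] | intermediate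
20 | C11 triethylsilyl enol ether of the ring D-closed 15-ketone (bicyclo[3.2.1]octane formed, C16 is CH2) | C1C(=O)[C@]23C[C@H]1C=C(O[Si](CC)(CC)CC)[C@H]2[C@@]1(CCC[C@@]2(C)COC(=O)[C@H]21)COC3=O | intermediate
21 | 16-(dimethylaminomethyl) 15-ketone, C11 silyl enol ether (C16 configuration not defined) | CN(C)CC1C(=O)[C@]23C[C@H]1C=C(O[Si](CC)(CC)CC)[C@H]2[C@@]1(CCC[C@@]2(C)COC(=O)[C@H]21)COC3=O | intermediate
22 | 16-(trimethylammoniomethyl) 15-ketone iodide, C11 silyl enol ether | C[N+](C)(C)CC1C(=O)[C@]23C[C@H]1C=C(O[Si](CC)(CC)CC)[C@H]2[C@@]1(CCC[C@@]2(C)COC(=O)[C@H]21)COC3=O.[I-] | intermediate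
23 | 16-methylene 15-ketone with C11 triethylsilyl enol ether | C=C1C(=O)[C@]23C[C@H]1C=C(O[Si](CC)(CC)CC)[C@H]2[C@@]1(CCC[C@@]2(C)COC(=O)[C@H]21)COC3=O | intermediate
24 | 16-methylene-11,15-dione (both lactones in place) | C=C1C(=O)[C@]23C[C@H]1CC(=O)[C@H]2[C@@]1(CCC[C@@]2(C)COC(=O)[C@H]21)COC3=O | intermediate
25 | guidongnin C | C[C@H]1C(=O)[C@]23C[C@H]1C[C@@H](O)[C@H]2[C@@]1(CCC[C@@]2(C)COC(=O)[C@H]21)COC3=O | target

**Step count**

Total steps: 17. Longest linear sequence: 17 steps (1 and 2 to 25).

**Steps most likely to fail**

Step 4 (proposed new method). The hindered (Z)-diene may react too slowly under iminium catalysis, so that the uncatalysed, non-selective cycloaddition takes over, or the facial selectivity may be poor or opposite. Both would erode or invert the absolute configuration of C4 and C5. The fallback sets out from 6 and returns at 7 and uses known chemistry only. Heating 6 in toluene at about 120 °C should give the cis-fused adduct as a racemate, that is 7 together with its enantiomer F1 (thermal ester-tethered Diels–Alder reaction of a (Z)-dienyl ester). Acetalisation of the mixture with (R,R)-hydrobenzoin (pyridinium p-toluenesulfonate, benzene, water removal) should give the diastereomeric dioxolanes: the (R,R)-hydrobenzoin acetal of 7, F2, and the (R,R)-hydrobenzoin acetal of the enantiomer, F3. These are separated by chromatography or crystallisation, and mild acid hydrolysis of F2 (aqueous CF3CO2H) returns 7.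

Step 11. The cycloaddition may be too slow at a temperature the silyl dienol ether and the acrylate tolerate, because the ester tether disfavours the reactive conformer and the regiochemistry imposed by the tether is electronically mismatched; polymerisation or stepwise addition at C14 could then compete. The fallback sets out from 12 and returns at 16. Esterification of 12 with propiolic acid (DCC, DMAP cat., −20 °C) should give the propiolate vinyl ketone F4, and silylation (TBSOTf, Et3N) the silyloxydiene propiolate F5. The alkynoate dienophile has a less strained tether transition state and should cyclise at lower temperature (toluene, 110–140 °C) to the cyclohexa-1,4-diene lactone F6, in which C9 is set by the same allylic-strain control. Conjugate reduction of the unsaturated δ-lactone of F6 with LiBH(sBu)3 at −78 °C generates the same C8 lactone enolate as in step 12, and trapping with acetaldehyde (reductive aldol reaction) gives 16.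

Step 17. The lactones may be reduced or opened by the dissolving metal, or the C15 enolate may equilibrate on quenching so that the C16 configuration is lost. The fallback sets out from 24 and ends at 25, separating the three events. Copper hydride-catalysed 1,4-hydrosilylation of the α-methylene ketone ([(Ph3P)CuH]6 cat., Et3SiH, toluene) should give the C15 triethylsilyl enol ether 11-ketone F7. Reduction of the now isolated C11 ketone with SmI2 in THF/MeOH (single-electron reduction through the ketyl, lactones untouched) should give the equatorial 11-alcohol silyl enol ether F8. Protodesilylation with HF·pyridine at low temperature then delivers the proton to C16 from the exo face and gives 25.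

Further compounds
F1 | step 4 | enantiomer of 7 | O=C[C@H]1CC=C[C@]2(C)COC(=O)[C@@H]21
F2 | step 4 | (R,R)-hydrobenzoin acetal of 7 (4,5-diphenyl-1,3-dioxolane at C20) | C1(O[C@H](c2ccccc2)[C@@H](c2ccccc2)O1)[C@@H]1CC=C[C@@]2(C)COC(=O)[C@H]21
F3 | step 4 | (R,R)-hydrobenzoin acetal of the enantiomer of 7 | C1(O[C@H](c2ccccc2)[C@@H](c2ccccc2)O1)[C@H]1CC=C[C@]2(C)COC(=O)[C@@H]21
F4 | step 11 | propiolate vinyl ketone (propiolate ester of 12) | C=CC(=O)C[C@@]1(CCC[C@@]2(C)COC(=O)[C@H]21)COC(=O)C#C
F5 | step 11 | silyloxydiene propiolate | C=C/C(O[Si](C)(C)C(C)(C)C)=C/[C@@]1(CCC[C@@]2(C)COC(=O)[C@H]21)COC(=O)C#C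
F6 | step 11 | cyclohexa-1,4-diene lactone (C8=C14 conjugated with the δ-lactone, C11 silyl enol ether) | O=C1OC[C@]4(CCC[C@@]3(C)COC(=O)[C@H]34)[C@@H]2C(O[Si](C)(C)C(C)(C)C)=CCC=C12
F7 | step 17 | C15 triethylsilyl enol ether 11-ketone (C16 methyl on the enol double bond) | CC1=C(O[Si](CC)(CC)CC)[C@]23C[C@H]1CC(=O)[C@H]2[C@@]1(CCC[C@@]2(C)COC(=O)[C@H]21)COC3=O
F8 | step 17 | equatorial 11-alcohol with C15 triethylsilyl enol ether | CC1=C(O[Si](CC)(CC)CC)[C@]23C[C@H]1C[C@@H](O)[C@H]2[C@@]1(CCC[C@@]2(C)COC(=O)[C@H]21)COC3=O
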